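**Retrosynthetic overview**

1. The target comes from an acetonide-protected, mono-silylated diol by one double benzoylation and one acidic deprotection. The two oxygens that are benzoylated are the ones the key step delivers as an acetate oxygen and as the acyl oxygen.
2. The cis-diol at ring C4/C5 comes from OsO4 addition to the leftover alkene of a cyclohexa-1,4-diene, anti to the two allylic oxygens.
3. The only carbocycle is made in one catalytic enantioselective [4+2] cycloaddition: a propioloyl unit (ring C1=C2 plus the exocyclic carbon) adds across (1E,3E)-1-acetoxy-4-silyloxybutadiene (ring C3–C6).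
4. Enabling feature: in the cyclohexene ring, the C1=C2 double bond (C1 bearing the CH2O carbon) lies between two oxygen-bearing allylic carbons, C3 and C6, that are cis to each other, and C4/C5 carry a cis-diol on the opposite face. This is the pattern left by an alkyne added across the termini of an E,E-1,4-dioxygenated diene whose remaining alkene is then dihydroxylated.
5. Ring order: cyclohexadiene (step 3), then a temporary dioxolane (step 5, removed in step 8). The diene comes from commercial (E,E)-1,4-diacetoxybutadiene by mono enol-acetate cleavage and silylation.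

Key step: step 3

Assumption: the sense of induction in step 3 is taken from the square-planar copper–bis(oxazoline) chelate model given there, which assigns the (S,S)-ligand to the required (1S,4R)-adduct; if the sense proves opposite, the equally available (R,R)-ligand is used with no other change.

**Route**

Step 1
Reactants: 1 (1E,3E)-buta-1,3-diene-1,4-diyl diacetate
Product: 3 (1E,3E)-4-[(tert-butyldimethylsilyl)oxy]buta-1,3-dien-1-yl acetate, via lithium dienolate 2 (not isolated)
Conditions: MeLi (2.0 equiv, slow addition), THF, −78 °C; then TBSCl, DMPU, −78 → 0 °C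
Reagents that add atoms: tert-butyldimethylsilyl chloride, CC(C)(C)[Si](C)(C)Cl
Why: Cleavage of an enol acetate with MeLi gives the lithium enolate with retention of double-bond geometry, the first cleavage turns the molecule into an electron-rich dienolate whose remaining ester is deactivated toward a second attack so the reaction should be holdable at the mono stage, and O-silylation by the hard silyl chloride then fixes the E,E geometry; no stereocentre is formed.

Step 2
Reactants: 4 propiolic acid; 5 3,5-dimethyl-1H-pyrazole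
Product: 6 1-(3,5-dimethyl-1H-pyrazol-1-yl)prop-2-yn-1-one
Conditions: DCC, CH2Cl2, −20 → 0 °C
Reagents that add atoms: none
Why: Carbodiimide-mediated N-acylation of the pyrazole N–H by the O-acylisourea of propiolic acid gives the chelating N-acylpyrazole, the low temperature keeping conjugate addition of the pyrazole to the ynoyl unit in check; no stereocentre is formed.

Step 3
Reactants: 3 (1E,3E)-4-[(tert-butyldimethylsilyl)oxy]buta-1,3-dien-1-yl acetate; 6 1-(3,5-dimethyl-1H-pyrazol-1-yl)prop-2-yn-1-one
Product: 7 (1S,4R)-4-[(tert-butyldimethylsilyl)oxy]-3-(3,5-dimethyl-1H-pyrazole-1-carbonyl)cyclohexa-2,5-dien-1-yl acetate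
Conditions: [Cu((S,S)-t-Bu-box)](SbF6)2 (10 mol %, preformed from CuCl2, AgSbF6 and 2,2'-(propane-2,2-diyl)bis[(4S)-4-tert-butyl-4,5-dihydro-1,3-oxazole]), 4 Å molecular sieves, CH2Cl2, −40 → −20 °C; the adduct is taken on without storage
Reagents that add atoms: none
Why: The divalent copper centre chelates the carbonyl oxygen and N2 of 6 and lowers the ynoyl LUMO, and diene 3 adds in a concerted but asynchronous normal-demand Diels–Alder reaction in which the bond from the acetoxy-bearing diene terminus to the alkyne β-carbon is the more advanced one. The closest known reaction types are the copper–bis(oxazoline)-catalysed Diels–Alder reaction of chelating N-acyl dienophiles with 1-acyloxybutadienes and the chiral-copper-catalysed Diels–Alder reaction of propioloylpyrazoles with dienes. The cyclohexa-1,4-diene ring is closed by this intermolecular [4+2] cycloaddition, suprafacial on both partners, both ring bonds forming in the same event. The two new stereocentres should come out cis because both oxygens are outside substituents of the E,E-diene, and their absolute configuration is set by the ligand: the tert-butyl group next to the bound carbonyl screens one face of the chelate plane, and the diene stacks on the open face with its central carbons over the copper-bound carbonyl. The step needs regioselectivity (the silyloxy group is by far the stronger donor, which puts the largest HOMO coefficient on the acetoxy-bearing terminus, so the silyloxy carbon ends up next to the acyl-bearing ring carbon), periselectivity for [4+2] over open-chain Mukaiyama-type addition or [2+2] (helped by the s-cis-capable E,E geometry and low temperature), and survival of the doubly allylic adduct (no base is present, and the acidic ring hydrogen is paired with the poor silyloxy leaving group, not with the acetate).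

Step 4
Reactants: 7 (1S,4R)-4-[(tert-butyldimethylsilyl)oxy]-3-(3,5-dimethyl-1H-pyrazole-1-carbonyl)cyclohexa-2,5-dien-1-yl acetate
Product: 8 (1R,4S,5S,6R)-4-[(tert-butyldimethylsilyl)oxy]-3-(3,5-dimethyl-1H-pyrazole-1-carbonyl)-5,6-dihydroxycyclohex-2-en-1-yl acetate
Conditions: OsO4 (3 mol %), NMO (1.5 equiv), acetone–H2O (10:1), 0 °C → rt
Reagents that add atoms: osmium tetroxide, O=[Os](=O)(=O)=O; 4-methylmorpholine N-oxide (reoxidant), C[N+]1([O-])CCOCC1; water, O
Why: Upjohn dihydroxylation: OsO4 adds suprafacially to the electron-richer, unconjugated ring alkene (the acylated alkene is electron-poor and is left) from the face anti to both allylic oxygen substituents, as known for the osmylation of cis-3,6-diacyloxycyclohexenes, which should set the two new carbinol centres cis to each other and trans to their oxygenated neighbours.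

Step 5
Reactants: 8 (1R,4S,5S,6R)-4-[(tert-butyldimethylsilyl)oxy]-3-(3,5-dimethyl-1H-pyrazole-1-carbonyl)-5,6-dihydroxycyclohex-2-en-1-yl acetate
Product: 9 (3aS,4R,7S,7aS)-7-[(tert-butyldimethylsilyl)oxy]-6-(3,5-dimethyl-1H-pyrazole-1-carbonyl)-2,2-dimethyl-3a,4,7,7a-tetrahydro-1,3-benzodioxol-4-yl acetate
Conditions: 2,2-dimethoxypropane, pyridinium p-toluenesulfonate (cat.), CH2Cl2, rt
Reagents that add atoms: 2,2-dimethoxypropane, COC(C)(C)OC
Why: Acid-catalysed transacetalisation converts the cis-1,2-diol into the cis-fused isopropylidene acetal, which blocks acyl migration from the neighbouring acetate and leaves no free hydroxyl for the later acylation; no stereocentre is changed.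

Step 6
Reactants: 9 (3aS,4R,7S,7aS)-7-[(tert-butyldimethylsilyl)oxy]-6-(3,5-dimethyl-1H-pyrazole-1-carbonyl)-2,2-dimethyl-3a,4,7,7a-tetrahydro-1,3-benzodioxol-4-yl acetate
Product: 10 (3aS,4R,7S,7aS)-7-[(tert-butyldimethylsilyl)oxy]-6-(hydroxymethyl)-2,2-dimethyl-3a,4,7,7a-tetrahydro-1,3-benzodioxol-4-ol
Conditions: i-Bu2AlH (6 equiv), CH2Cl2, −78 → −30 °C; aq. potassium sodium tartrate work-up
Reagents that add atoms: none
Why: i-Bu2AlH reduces the N-acylpyrazole (an activated amide) through the aldehyde to the allylic alcohol with 1,2-selectivity and at the same time cleaves the acetate reductively, while the silyl ether and the acetal are inert; no stereocentre is touched.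

Step 7
Reactants: 10 (3aS,4R,7S,7aS)-7-[(tert-butyldimethylsilyl)oxy]-6-(hydroxymethyl)-2,2-dimethyl-3a,4,7,7a-tetrahydro-1,3-benzodioxol-4-ol
Product: 11 [(3aS,4S,7R,7aS)-7-(benzoyloxy)-4-[(tert-butyldimethylsilyl)oxy]-2,2-dimethyl-3a,4,7,7a-tetrahydro-1,3-benzodioxol-5-yl]methyl benzoate
Conditions: BzCl (2.5 equiv), pyridine, DMAP (cat.), CH2Cl2, 0 °C → rt
Reagents that add atoms: benzoyl chloride, O=C(Cl)c1ccccc1
Why: DMAP-catalysed acylation benzoylates the only two free hydroxyls, the primary allylic one and the secondary allylic one that the cycloaddition delivered as the acetate, while the third ring carbinol stays silylated; no stereocentre is touched.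

Step 8
Reactants: 11 [(3aS,4S,7R,7aS)-7-(benzoyloxy)-4-[(tert-butyldimethylsilyl)oxy]-2,2-dimethyl-3a,4,7,7a-tetrahydro-1,3-benzodioxol-5-yl]methyl benzoate
Product: 12 [(3R,4R,5R,6S)-3-(benzoyloxy)-4,5,6-trihydroxycyclohex-1-en-1-yl]methyl benzoate
Conditions: CF3CO2H–H2O–THF (4:1:1), 0 °C → rt
Reagents that add atoms: none
Why: Aqueous acid hydrolyses the isopropylidene acetal and the secondary silyl ether in one operation while the benzoates, which tolerate acid at this temperature, stay in place, giving the target with all four stereocentres unchanged.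

**Compound list**

1 | (1E,3E)-buta-1,3-diene-1,4-diyl diacetate | CC(=O)O/C=C/C=C/OC(C)=O | starting material
2 | lithium (1E,3E)-4-acetoxybuta-1,3-dien-1-olate | [Li+].[O-]/C=C/C=C/OC(C)=O | intermediate (not isolated)
3 | (1E,3E)-4-[(tert-butyldimethylsilyl)oxy]buta-1,3-dien-1-yl acetate | CC(=O)O/C=C/C=C/O[Si](C)(C)C(C)(C)C | intermediate
4 | propiolic acid (prop-2-ynoic acid) | OC(=O)C#C | starting material
5 | 3,5-dimethyl-1H-pyrazole | Cc1cc(C)[nH]n1 | starting material
6 | 1-(3,5-dimethyl-1H-pyrazol-1-yl)prop-2-yn-1-one | C#CC(=O)n1nc(C)cc1C | intermediate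
7 | (1S,4R)-4-[(tert-butyldimethylsilyl)oxy]-3-(3,5-dimethyl-1H-pyrazole-1-carbonyl)cyclohexa-2,5-dien-1-yl acetate (acetoxy and silyloxy cis) | Cc1cc(C)n(n1)C(=O)C1=C[C@@H](OC(C)=O)C=C[C@H]1O[Si](C)(C)C(C)(C)C | intermediate
8 | (1R,4S,5S,6R)-4-[(tert-butyldimethylsilyl)oxy]-3-(3,5-dimethyl-1H-pyrazole-1-carbonyl)-5,6-dihydroxycyclohex-2-en-1-yl acetate (diol anti to acetoxy and silyloxy) | Cc1cc(C)n(n1)C(=O)C1=C[C@@H](OC(C)=O)[C@H](O)[C@H](O)[C@H]1O[Si](C)(C)C(C)(C)C | intermediate
9 | (3aS,4R,7S,7aS)-7-[(tert-butyldimethylsilyl)oxy]-6-(3,5-dimethyl-1H-pyrazole-1-carbonyl)-2,2-dimethyl-3a,4,7,7a-tetrahydro-1,3-benzodioxol-4-yl acetate | Cc1cc(C)n(n1)C(=O)C1=C[C@@H](OC(C)=O)[C@@H]2OC(C)(C)O[C@@H]2[C@H]1O[Si](C)(C)C(C)(C)C | intermediate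
10 | (3aS,4R,7S,7aS)-7-[(tert-butyldimethylsilyl)oxy]-6-(hydroxymethyl)-2,2-dimethyl-3a,4,7,7a-tetrahydro-1,3-benzodioxol-4-ol | OCC1=C[C@@H](O)[C@@H]2OC(C)(C)O[C@@H]2[C@H]1O[Si](C)(C)C(C)(C)C | intermediate
11 | [(3aS,4S,7R,7aS)-7-(benzoyloxy)-4-[(tert-butyldimethylsilyl)oxy]-2,2-dimethyl-3a,4,7,7a-tetrahydro-1,3-benzodioxol-5-yl]methyl benzoate | O=C(OCC1=C[C@@H](OC(=O)c2ccccc2)[C@@H]3OC(C)(C)O[C@@H]3[C@H]1O[Si](C)(C)C(C)(C)C)c1ccccc1 | intermediate
12 | [(3R,4R,5R,6S)-3-(benzoyloxy)-4,5,6-trihydroxycyclohex-1-en-1-yl]methyl benzoate | O=C(OCC1=C[C@@H](OC(=O)c2ccccc2)[C@H](O)[C@H](O)[C@H]1O)c1ccccc1 | target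

**Step count and risks**

Total step count: 8. Longest linear sequence: 7 (steps 1, 3, 4, 5, 6, 7, 8).

Most likely to fail, first: step 3. The silyl dienol ether may add to the copper-bound ynoyl unit stepwise (Mukaiyama-type), ending in open-chain or four-membered products. Enantiofacial discrimination may be weak with a linear dienophile, and adventitious acid may desilylate the diene or aromatise the adduct. The fallback sets out from 3 and 4 and comes back at 10; it drops the Lewis acid and controls configuration with a covalent auxiliary. Propiolic acid 4 is N-acylated onto (S)-4-benzyl-1,3-oxazolidin-2-one (DCC, DMAP cat., CH2Cl2, 0 °C) to give (S)-4-benzyl-3-propioloyl-1,3-oxazolidin-2-one F1. Uncatalysed thermal cycloaddition of F1 with 3 (toluene, 40–60 °C) is a concerted process with the same regiochemistry and should give two diastereomeric adducts, separable by chromatography or crystallisation. The one with the (1S,4R) ring is the auxiliary-bearing cyclohexadienyl acetate F2. Dihydroxylation as in step 4 should give the auxiliary-bearing diol F3, and acetonide formation as in step 5 the auxiliary-bearing acetonide F4. LiBH4 (THF, 1 equiv MeOH, 0 °C) then removes auxiliary and acetate to give 10.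

Second: step 1. The cleavage may not stop at the mono-enolate (statistical over-cleavage, intermolecular acetyl transfer), or the dienolate may lose its E,E geometry. The fallback sets out from 1 and comes back at 12. It uses symmetrical 1 itself as the diene, so no regiochemical question arises, and tells the two ring carbinols apart later through the 1,3-diol that only one of them forms with the hydroxymethyl group. Cycloaddition of 1 with 6 under the conditions of step 3 should give the diacetate adduct F5. OsO4/NMO then gives the diacetate diol F6, and 2,2-dimethoxypropane with acid gives the diacetate acetonide F7. i-Bu2AlH reduces F7 to the acetonide triol F8. t-Bu2Si(OTf)2 with 2,6-lutidine bridges the primary hydroxyl and the neighbouring ring hydroxyl as the di-tert-butylsilylene F9. BzCl/pyridine/DMAP acylates the remaining carbinol to give the silylene monobenzoate F10. HF·pyridine followed by aqueous CF3CO2H frees the tetraol monobenzoate F11. BzCl (1 equiv), 2,4,6-collidine, CH2Cl2, −78 °C should then acylate the primary hydroxyl selectively to give 12.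

Third: step 8. Acid may promote benzoyl migration onto the newly freed neighbouring hydroxyls, or the hindered silyl ether may not come off under conditions mild enough to spare the allylic benzoate. The fallback sets out from 8 and comes back at 12; it avoids the acetal and aqueous acid by using only silyl protection, removed by fluoride. TESOTf with 2,6-lutidine (CH2Cl2, −78 °C) converts 8 into the bis(triethylsilyl) ether F12. i-Bu2AlH as in step 6 gives the tris-silylated diol F13. BzCl/pyridine/DMAP gives the tris-silylated dibenzoate F14. HF·pyridine buffered with excess pyridine (THF, 0 °C → rt) removes all three silyl groups to give 12.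

**Further compounds**

F1 | step 3 | (S)-4-benzyl-3-propioloyl-1,3-oxazolidin-2-one | C#CC(=O)N1[C@@H](Cc2ccccc2)COC1=O
F2 | step 3 | (1S,4R)-3-{[(4S)-4-benzyl-2-oxo-1,3-oxazolidin-3-yl]carbonyl}-4-[(tert-butyldimethylsilyl)oxy]cyclohexa-2,5-dien-1-yl acetate | O=C(N1[C@@H](Cc2ccccc2)COC1=O)C1=C[C@@H](OC(C)=O)C=C[C@H]1O[Si](C)(C)C(C)(C)C
F3 | step 3 | (1R,4S,5S,6R)-3-{[(4S)-4-benzyl-2-oxo-1,3-oxazolidin-3-yl]carbonyl}-4-[(tert-butyldimethylsilyl)oxy]-5,6-dihydroxycyclohex-2-en-1-yl acetate | O=C(N1[C@@H](Cc2ccccc2)COC1=O)C1=C[C@@H](OC(C)=O)[C@H](O)[C@H](O)[C@H]1O[Si](C)(C)C(C)(C)C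
F4 | step 3 | (3aS,4R,7S,7aS)-6-{[(4S)-4-benzyl-2-oxo-1,3-oxazolidin-3-yl]carbonyl}-7-[(tert-butyldimethylsilyl)oxy]-2,2-dimethyl-3a,4,7,7a-tetrahydro-1,3-benzodioxol-4-yl acetate | O=C(N1[C@@H](Cc2ccccc2)COC1=O)C1=C[C@@H](OC(C)=O)[C@@H]2OC(C)(C)O[C@@H]2[C@H]1O[Si](C)(C)C(C)(C)C
F5 | step 1 | (1R,4S)-2-(3,5-dimethyl-1H-pyrazole-1-carbonyl)cyclohexa-2,5-diene-1,4-diyl diacetate (cis) | Cc1cc(C)n(n1)C(=O)C1=C[C@@H](OC(C)=O)C=C[C@H]1OC(C)=O
F6 | step 1 | 2-(3,5-dimethyl-1H-pyrazole-1-carbonyl)-5,6-dihydroxycyclohex-2-ene-1,4-diyl diacetate (diol anti to both acetates) | Cc1cc(C)n(n1)C(=O)C1=C[C@@H](OC(C)=O)[C@H](O)[C@H](O)[C@H]1OC(C)=O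
F7 | step 1 | isopropylidene acetal of F6 | Cc1cc(C)n(n1)C(=O)C1=C[C@@H](OC(C)=O)[C@@H]2OC(C)(C)O[C@@H]2[C@H]1OC(C)=O
F8 | step 1 | 5-(hydroxymethyl)-2,2-dimethyl-3a,4,7,7a-tetrahydro-1,3-benzodioxole-4,7-diol (both ring hydroxyls anti to the acetal oxygens) | OCC1=C[C@@H](O)[C@@H]2OC(C)(C)O[C@@H]2[C@H]1O
F9 | step 1 | di-tert-butylsilylene derivative of F8 bridging the primary oxygen and the adjacent ring oxygen | CC(C)(C)[Si]1(OCC2=C[C@@H](O)[C@@H]3OC(C)(C)O[C@@H]3[C@H]2O1)C(C)(C)C
F10 | step 1 | benzoate of F9 at the remaining ring carbinol | CC(C)(C)[Si]1(OCC2=C[C@@H](OC(=O)c4ccccc4)[C@@H]3OC(C)(C)O[C@@H]3[C@H]2O1)C(C)(C)C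
F11 | step 1 | (1R,4S,5R,6R)-4,5,6-trihydroxy-3-(hydroxymethyl)cyclohex-2-en-1-yl benzoate | OCC1=C[C@@H](OC(=O)c2ccccc2)[C@H](O)[C@H](O)[C@H]1O
F12 | step 8 | 4-[(tert-butyldimethylsilyl)oxy]-3-(3,5-dimethyl-1H-pyrazole-1-carbonyl)-5,6-bis[(triethylsilyl)oxy]cyclohex-2-en-1-yl acetate (ring configuration as in 8) | Cc1cc(C)n(n1)C(=O)C1=C[C@@H](OC(C)=O)[C@H](O[Si](CC)(CC)CC)[C@H](O[Si](CC)(CC)CC)[C@H]1O[Si](C)(C)C(C)(C)C
F13 | step 8 | 4-[(tert-butyldimethylsilyl)oxy]-3-(hydroxymethyl)-5,6-bis[(triethylsilyl)oxy]cyclohex-2-en-1-ol (ring configuration as in 8) | OCC1=C[C@@H](O)[C@H](O[Si](CC)(CC)CC)[C@H](O[Si](CC)(CC)CC)[C@H]1O[Si](C)(C)C(C)(C)C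
F14 | step 8 | {3-(benzoyloxy)-6-[(tert-butyldimethylsilyl)oxy]-4,5-bis[(triethylsilyl)oxy]cyclohex-1-en-1-yl}methyl benzoate (ring configuration as in 12) | O=C(OCC1=C[C@@H](OC(=O)c2ccccc2)[C@H](O[Si](CC)(CC)CC)[C@H](O[Si](CC)(CC)CC)[C@H]1O[Si](C)(C)C(C)(C)C)c1ccccc1
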